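**Plan**

- Numbering: naphthalene C1 (H), C2 (OH), C3 (CH2Ar), C4 (aryl). Ring A is C4a, C5–C8, C8a (6-OMe, 7-OH, 8-OMe). Ring B is C1–C4, C4a, C8a.
- Enabling feature: in ring B the C1=C2 bond links a bare CH, bonded to ring A at C8a, to C2, the only oxygen-bearing carbon of that ring. Olefin metathesis between a vinyl group on C8a and a CH2=C(OSiR3) group on C3 would leave exactly this bond.
- Cuts, in order: O–Bn and O–Si; C1=C2 (opens ring B); the enol CH2 back through a methyl ketone to an ester; C3–CH2Ar and C4–aryl together (alkynoate carbocupration/alkylation); the alkyne from the formyl group and the vinyl group from an aryl bromide on ring A.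
- Forward: ring A comes intact from syringaldehyde and receives vinyl and propiolate arms. The 4-aryl and 3-benzyl groups are joined across the alkyne, and the ester becomes the methyl ketone and then its TBS dienol ether. Ring B closes last and is aromatic at once; fluoride and hydrogenolysis finish the synthesis.
- Stereochemistry: the target has no stereocentre. The only element that matters is the geometry of the tetrasubstituted C3=C4 alkene (ring A cis to the C2 arm). Syn carbocupration with retention in the alkylation sets it, and it is absorbed into the arene.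

Key step: step 15

Assumption: the target SMILES carries no stereodescriptor, so the hindered C4–aryl axis is left uncontrolled; the compound is racemic should that axis be configurationally stable.

**Step 1**
Reactants: 1 syringaldehyde
Product: 2 4-(benzyloxy)-3,5-dimethoxybenzaldehyde
Conditions: BnBr, K2CO3, DMF, 60 °C
Reagents that add atoms: benzyl bromide, BrCc1ccccc1
Why: Williamson etherification, in which the para-formyl phenol is the only acidic site and its phenoxide is alkylated by the benzylic bromide, installing a group that lasts until the final hydrogenolysis.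

**Step 2**
Reactants: 2 4-(benzyloxy)-3,5-dimethoxybenzaldehyde
Product: 3 4-(benzyloxy)-2-bromo-3,5-dimethoxybenzaldehyde
Conditions: NBS (1.05 equiv), MeCN, 0 °C → rt, dark
Reagents that add atoms: N-bromosuccinimide, O=C1CCC(=O)N1Br
Why: Electrophilic aromatic bromination, in which the two free positions are equivalent (each ortho to one methoxy group and para to the other), the plain phenyl ring of the benzyl ether cannot compete, and a polar solvent in the dark keeps NBS away from radical benzylic bromination.

**Step 3**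
Reactants: 3 4-(benzyloxy)-2-bromo-3,5-dimethoxybenzaldehyde
Product: 4 4-(benzyloxy)-2-ethenyl-3,5-dimethoxybenzaldehyde
Conditions: vinylboronic acid pinacol ester, PdCl2(dppf) (5 mol %), K2CO3, 1,4-dioxane/H2O, 85 °C
Reagents that add atoms: 2-ethenyl-4,4,5,5-tetramethyl-1,3,2-dioxaborolane, C=CB1OC(C)(C)C(C)(C)O1
Why: Suzuki–Miyaura vinylation of an aryl bromide activated by its ortho formyl group, under conditions to which the non-enolisable aldehyde and the benzyl ether are inert.

**Step 4**
Reactants: 4 4-(benzyloxy)-2-ethenyl-3,5-dimethoxybenzaldehyde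
Product: 5 2-(benzyloxy)-4-ethenyl-5-ethynyl-1,3-dimethoxybenzene
Conditions: dimethyl (1-diazo-2-oxopropyl)phosphonate, K2CO3, MeOH, rt
Reagents that add atoms: dimethyl (1-diazo-2-oxopropyl)phosphonate, COP(=O)(OC)C(=[N+]=[N-])C(C)=O
Why: Ohira–Bestmann (Seyferth–Gilbert) homologation, in which the diazomethylphosphonate anion released by methanolysis olefinates the aldehyde and loss of N2 with 1,2-hydrogen shift gives the terminal alkyne, with no alkyllithium present that could add to the styrene.

**Step 5**
Reactants: 5 2-(benzyloxy)-4-ethenyl-5-ethynyl-1,3-dimethoxybenzene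
Product: 7 methyl 3-[4-(benzyloxy)-2-ethenyl-3,5-dimethoxyphenyl]prop-2-ynoate, via lithium acetylide 6 (not isolated)
Conditions: LiN(SiMe3)2, THF, −78 °C; ClCO2Me, −78 → 0 °C
Reagents that add atoms: methyl chloroformate, COC(=O)Cl
Why: Acetylide acylation, in which the hindered amide base removes only the alkyne proton without touching the vinyl group and the lithium acetylide is C-acylated by the chloroformate.

**Step 6**
Reactants: 8 4-bromo-3-methoxyphenol
Product: 9 4-(benzyloxy)-1-bromo-2-methoxybenzene
Conditions: BnBr, K2CO3, acetone, reflux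
Reagents that add atoms: benzyl bromide, BrCc1ccccc1
Why: Williamson etherification of the only acidic OH, masking the phenol so that the aryl bromide can later be metalated.

**Step 7**
Reactants: 10 vanillyl alcohol
Product: 11 [4-(benzyloxy)-3-methoxyphenyl]methanol
Conditions: BnBr (1.0 equiv), K2CO3, acetone, reflux
Reagents that add atoms: benzyl bromide, BrCc1ccccc1
Why: Chemoselective Williamson etherification, since carbonate deprotonates only the phenol, which is far more acidic than the benzylic alcohol, so the primary OH stays free.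

**Step 8**
Reactants: 11 [4-(benzyloxy)-3-methoxyphenyl]methanol
Product: 12 1-(benzyloxy)-4-(bromomethyl)-2-methoxybenzene
Conditions: PBr3 (0.4 equiv), Et2O, 0 °C; used crude at once
Reagents that add atoms: phosphorus tribromide, BrP(Br)Br
Why: Conversion of a primary benzylic alcohol to the bromide through its phosphite ester (SN2 displacement), with the labile electron-rich bromide taken on without chromatography.

**Step 9**
Reactants: 9 4-(benzyloxy)-1-bromo-2-methoxybenzene; 7 methyl 3-[4-(benzyloxy)-2-ethenyl-3,5-dimethoxyphenyl]prop-2-ynoate; 12 1-(benzyloxy)-4-(bromomethyl)-2-methoxybenzene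
Product: 16 methyl (2E)-2-[4-(benzyloxy)-3-methoxybenzyl]-3-[4-(benzyloxy)-2-ethenyl-3,5-dimethoxyphenyl]-3-[4-(benzyloxy)-2-methoxyphenyl]prop-2-enoate (ring A cis to CO2Me), via arylmagnesium bromide 13 (not isolated), via arylcopper 14 (not isolated), via alkenylcopper 15 (not isolated)
Conditions: 9, Mg, THF, 50 °C; CuBr·SMe2 (1 equiv per Grignard), THF, −40 °C; 7, −78 °C; HMPA, 12 (excess), −78 → −30 °C
Reagents that add atoms: none
Why: Carbocupration of an alkynoate followed by alkylation of the α-(alkoxycarbonyl)alkenylcopper, a known entry to fully substituted acrylates, in which aryl and copper add syn with the aryl group at the β-carbon so that ring A ends cis to the ester, and the C–Cu bond is replaced by the benzylic carbon with retention provided the mixture stays cold enough to prevent leakage through the copper allenolate, which the polar additive and the very reactive benzylic bromide allow.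

**Step 10**
Reactants: 16 the tetrasubstituted methyl acrylate
Product: 17 (2E)-2-[4-(benzyloxy)-3-methoxybenzyl]-3-[4-(benzyloxy)-2-ethenyl-3,5-dimethoxyphenyl]-3-[4-(benzyloxy)-2-methoxyphenyl]prop-2-en-1-ol
Conditions: i-Bu2AlH (3 equiv), CH2Cl2, −78 → 0 °C; quench with Na2SO4·10H2O
Reagents that add atoms: none
Why: Ester reduction with diisobutylaluminium hydride, chosen because the small Lewis-acidic hydride still reaches a carbonyl flanked like a 2,6-disubstituted benzoate, where acyl substitution by carbon or nitrogen nucleophiles would be unreliable, while styrene, alkene geometry and benzyl ethers are left alone.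

**Step 11**
Reactants: 17 the allylic alcohol
Product: 18 (2E)-2-[4-(benzyloxy)-3-methoxybenzyl]-3-[4-(benzyloxy)-2-ethenyl-3,5-dimethoxyphenyl]-3-[4-(benzyloxy)-2-methoxyphenyl]prop-2-enal
Conditions: activated MnO2 (15 equiv), CH2Cl2, rt
Reagents that add atoms: none
Why: Allylic alcohol oxidation with MnO2 under neutral heterogeneous conditions, which stops at the aldehyde and avoids acid that could ionise the diaryl-substituted allylic alcohol or let the alkene rotate.

**Step 12**
Reactants: 18 the enal
Product: 19 (3E)-3-[4-(benzyloxy)-3-methoxybenzyl]-4-[4-(benzyloxy)-2-ethenyl-3,5-dimethoxyphenyl]-4-[4-(benzyloxy)-2-methoxyphenyl]but-3-en-2-ol (racemic at C2 of the butenol)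
Conditions: MeMgBr (1.5 equiv), THF, −78 → 0 °C; pH 7 buffer
Reagents that add atoms: methylmagnesium bromide, C[Mg]Br
Why: Grignard 1,2-addition, the fully substituted diaryl β-carbon being closed to conjugate attack; the new carbinol stereocentre forms without control and is erased in the next step.

**Step 13**
Reactants: 19 the secondary allylic alcohol
Product: 20 (3E)-3-[4-(benzyloxy)-3-methoxybenzyl]-4-[4-(benzyloxy)-2-ethenyl-3,5-dimethoxyphenyl]-4-[4-(benzyloxy)-2-methoxyphenyl]but-3-en-2-one
Conditions: IBX (1.5 equiv), DMSO/THF, rt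
Reagents that add atoms: none
Why: IBX oxidation of a secondary allylic alcohol to the enone, which releases no strong acid and at room temperature does not touch the benzylic positions or the styrene.

**Step 14**
Reactants: 20 the methyl ketone
Product: 22 tert-butyl({(3E)-3-[4-(benzyloxy)-3-methoxybenzyl]-4-[4-(benzyloxy)-2-ethenyl-3,5-dimethoxyphenyl]-4-[4-(benzyloxy)-2-methoxyphenyl]buta-1,3-dien-2-yl}oxy)dimethylsilane (ring A cis to the enol ether arm), via potassium enolate 21 (not isolated)
Conditions: KN(SiMe3)2 (1.2 equiv), THF, −78 °C; TBSCl (1.5 equiv), −78 → 0 °C; filtration through Et3N-deactivated silica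
Reagents that add atoms: tert-butyl(chloro)dimethylsilane, CC(C)(C)[Si](C)(C)Cl
Why: Kinetic enolate O-silylation, in which the acetyl CH3 carries the only protons α to the carbonyl and there are no γ-hydrogens, the amide base at −78 °C takes one of them faster than a C3 methylene proton, the potassium enolate silylates on oxygen, and the base-only protocol avoids Lewis-acid activation of the enone that could let the donor–acceptor alkene rotate.

**Step 15**
Reactants: 22 the TBS dienol ether
Product: 24 {[7-(benzyloxy)-3-[4-(benzyloxy)-3-methoxybenzyl]-4-[4-(benzyloxy)-2-methoxyphenyl]-6,8-dimethoxynaphthalen-2-yl]oxy}(tert-butyl)dimethylsilane, via ring A ruthenium alkylidene 23 (not isolated)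
Conditions: RuCl2(=CHPh)(PCy3)(SIMes) (second-generation Grubbs catalyst, 10 mol % in two portions), toluene (3 mM), 80 °C, Ar sparge
Reagents that add atoms: none
Why: Ring-closing olefin metathesis by the metallacyclobutane mechanism: the ruthenium alkylidene exchanges first onto the only monosubstituted alkene, the vinyl group on C8a, to give alkylidene 23, this adds [2+2] across the neighbouring CH2=C(OTBS) unit with ruthenium bonding to the CH2 terminus, and cycloreversion leaves the C1=C2 bond and Ru=CH2, which carries the chain while the two CH2 termini depart as ethene. The closest known reaction types are the ene–silyl enol ether ring-closing metathesis that gives cyclic silyl enol ethers and the arene-forming ring-closing metathesis of ortho-substituted styrenes. Ring B closes as a six-membered carbocycle in which four of the six atoms (C8a, C4a, C4, C3) are already held in a cis array, and because the new double bond completes the naphthalene π system the product cannot re-enter metathesis, so the closure is irreversible. No stereocentre is created and the E geometry of 22 is consumed in the arene. The step needs site selectivity (loading on the styrene rather than on the electron-rich enol ether, where a dormant heteroatom-stabilised carbene would form, and no reaction at C3=C4) and ring closure in preference to dimerisation; 1,1-disubstitution and the bulky silyl group keep the catalyst off the enol ether until the intramolecular encounter, full substitution protects C3=C4, and the two ortho substituents of the styrene together with high dilution suppress stilbene formation. Heating and ethene removal are chosen because the 8-methoxy group can chelate ruthenium in 23 and slow turnover.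

**Step 16**
Reactants: 24 the 2-silyloxynaphthalene
Product: 25 7-(benzyloxy)-3-[4-(benzyloxy)-3-methoxybenzyl]-4-[4-(benzyloxy)-2-methoxyphenyl]-6,8-dimethoxynaphthalen-2-ol
Conditions: Bu4NF (1.1 equiv), THF, 0 °C, under Ar
Reagents that add atoms: none
Why: Fluoride cleavage of an aryl silyl ether, driven by Si–F bond formation and the good naphthoxide leaving group, with benzyl and methyl ethers inert.

**Step 17**
Reactants: 25 the tribenzyl naphthol
Product: 26 3-(4-hydroxy-3-methoxybenzyl)-4-(4-hydroxy-2-methoxyphenyl)-6,8-dimethoxynaphthalene-2,7-diol (target, numbering of the plan)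
Conditions: H2 (1 atm), 10% Pd/C, EtOAc/MeOH, rt
Reagents that add atoms: none
Why: Catalytic hydrogenolysis of three aryl benzyl ethers, under which the naphthalene core, the diarylmethane CH2 and the methyl ethers are not attacked.

**Compound list**

1 | syringaldehyde | COc1cc(C=O)cc(OC)c1O | starting material
2 | 4-(benzyloxy)-3,5-dimethoxybenzaldehyde | COc1cc(C=O)cc(OC)c1OCc1ccccc1 | intermediate
3 | 4-(benzyloxy)-2-bromo-3,5-dimethoxybenzaldehyde | COc1cc(C=O)c(Br)c(OC)c1OCc1ccccc1 | intermediate
4 | 4-(benzyloxy)-2-ethenyl-3,5-dimethoxybenzaldehyde | C=Cc1c(C=O)cc(OC)c(OCc2ccccc2)c1OC | intermediate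
5 | 2-(benzyloxy)-4-ethenyl-5-ethynyl-1,3-dimethoxybenzene | C#Cc1cc(OC)c(OCc2ccccc2)c(OC)c1C=C | intermediate
6 | {[4-(benzyloxy)-2-ethenyl-3,5-dimethoxyphenyl]ethynyl}lithium | [Li]C#Cc1cc(OC)c(OCc2ccccc2)c(OC)c1C=C | intermediate
7 | methyl 3-[4-(benzyloxy)-2-ethenyl-3,5-dimethoxyphenyl]prop-2-ynoate | COC(=O)C#Cc1cc(OC)c(OCc2ccccc2)c(OC)c1C=C | intermediate
8 | 4-bromo-3-methoxyphenol | COc1cc(O)ccc1Br | starting material
9 | 4-(benzyloxy)-1-bromo-2-methoxybenzene | COc1cc(OCc2ccccc2)ccc1Br | intermediate
10 | vanillyl alcohol | COc1cc(CO)ccc1O | starting material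
11 | [4-(benzyloxy)-3-methoxyphenyl]methanol | COc1cc(CO)ccc1OCc1ccccc1 | intermediate
12 | 1-(benzyloxy)-4-(bromomethyl)-2-methoxybenzene | COc1cc(CBr)ccc1OCc1ccccc1 | intermediate
13 | [4-(benzyloxy)-2-methoxyphenyl]magnesium bromide | COc1cc(OCc2ccccc2)ccc1[Mg]Br | intermediate
14 | [4-(benzyloxy)-2-methoxyphenyl]copper | COc1cc(OCc2ccccc2)ccc1[Cu] | intermediate
15 | methyl (2Z)-3-[4-(benzyloxy)-2-ethenyl-3,5-dimethoxyphenyl]-3-[4-(benzyloxy)-2-methoxyphenyl]-2-cuprioprop-2-enoate (Cu cis to the 2-methoxyaryl group) | C=Cc1c(OC)c(OCc2ccccc2)c(OC)cc1/C(c1ccc(OCc2ccccc2)cc1OC)=C(/[Cu])C(=O)OC | intermediate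
16 | methyl (2E)-2-[4-(benzyloxy)-3-methoxybenzyl]-3-[4-(benzyloxy)-2-ethenyl-3,5-dimethoxyphenyl]-3-[4-(benzyloxy)-2-methoxyphenyl]prop-2-enoate | C=Cc1c(OC)c(OCc2ccccc2)c(OC)cc1/C(c1ccc(OCc2ccccc2)cc1OC)=C(/Cc1ccc(OCc2ccccc2)c(OC)c1)C(=O)OC | intermediate
17 | (2E)-2-[4-(benzyloxy)-3-methoxybenzyl]-3-[4-(benzyloxy)-2-ethenyl-3,5-dimethoxyphenyl]-3-[4-(benzyloxy)-2-methoxyphenyl]prop-2-en-1-ol | C=Cc1c(OC)c(OCc2ccccc2)c(OC)cc1/C(c1ccc(OCc2ccccc2)cc1OC)=C(/Cc1ccc(OCc2ccccc2)c(OC)c1)CO | intermediate
18 | (2E)-2-[4-(benzyloxy)-3-methoxybenzyl]-3-[4-(benzyloxy)-2-ethenyl-3,5-dimethoxyphenyl]-3-[4-(benzyloxy)-2-methoxyphenyl]prop-2-enal | C=Cc1c(OC)c(OCc2ccccc2)c(OC)cc1/C(c1ccc(OCc2ccccc2)cc1OC)=C(/Cc1ccc(OCc2ccccc2)c(OC)c1)C=O | intermediate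
19 | (3E)-3-[4-(benzyloxy)-3-methoxybenzyl]-4-[4-(benzyloxy)-2-ethenyl-3,5-dimethoxyphenyl]-4-[4-(benzyloxy)-2-methoxyphenyl]but-3-en-2-ol, racemic | C=Cc1c(OC)c(OCc2ccccc2)c(OC)cc1/C(c1ccc(OCc2ccccc2)cc1OC)=C(/Cc1ccc(OCc2ccccc2)c(OC)c1)C(C)O | intermediate
20 | (3E)-3-[4-(benzyloxy)-3-methoxybenzyl]-4-[4-(benzyloxy)-2-ethenyl-3,5-dimethoxyphenyl]-4-[4-(benzyloxy)-2-methoxyphenyl]but-3-en-2-one | C=Cc1c(OC)c(OCc2ccccc2)c(OC)cc1/C(c1ccc(OCc2ccccc2)cc1OC)=C(/Cc1ccc(OCc2ccccc2)c(OC)c1)C(C)=O | intermediate
21 | potassium (3E)-3-[4-(benzyloxy)-3-methoxybenzyl]-4-[4-(benzyloxy)-2-ethenyl-3,5-dimethoxyphenyl]-4-[4-(benzyloxy)-2-methoxyphenyl]buta-1,3-dien-2-olate | C=Cc1c(OC)c(OCc2ccccc2)c(OC)cc1/C(c1ccc(OCc2ccccc2)cc1OC)=C(/Cc1ccc(OCc2ccccc2)c(OC)c1)C(=C)[O-].[K+] | intermediate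
22 | tert-butyl({(3E)-3-[4-(benzyloxy)-3-methoxybenzyl]-4-[4-(benzyloxy)-2-ethenyl-3,5-dimethoxyphenyl]-4-[4-(benzyloxy)-2-methoxyphenyl]buta-1,3-dien-2-yl}oxy)dimethylsilane | C=Cc1c(OC)c(OCc2ccccc2)c(OC)cc1/C(c1ccc(OCc2ccccc2)cc1OC)=C(/Cc1ccc(OCc2ccccc2)c(OC)c1)C(=C)O[Si](C)(C)C(C)(C)C | intermediate
23 | RuCl2(SIMes)(=CH–aryl) alkylidene of 22 (Ru=CH on C8a in place of CH=CH2) | Cl[Ru](Cl)(=Cc1c(OC)c(OCc2ccccc2)c(OC)cc1/C(c1ccc(OCc2ccccc2)cc1OC)=C(/Cc1ccc(OCc2ccccc2)c(OC)c1)C(=C)O[Si](C)(C)C(C)(C)C)=C1N(c2c(C)cc(C)cc2C)CCN1c1c(C)cc(C)cc1C | intermediate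
24 | {[7-(benzyloxy)-3-[4-(benzyloxy)-3-methoxybenzyl]-4-[4-(benzyloxy)-2-methoxyphenyl]-6,8-dimethoxynaphthalen-2-yl]oxy}(tert-butyl)dimethylsilane | COc1cc(Cc2c(O[Si](C)(C)C(C)(C)C)cc3c(OC)c(OCc4ccccc4)c(OC)cc3c2-c2ccc(OCc5ccccc5)cc2OC)ccc1OCc1ccccc1 | intermediate
25 | 7-(benzyloxy)-3-[4-(benzyloxy)-3-methoxybenzyl]-4-[4-(benzyloxy)-2-methoxyphenyl]-6,8-dimethoxynaphthalen-2-ol | COc1cc(Cc2c(O)cc3c(OC)c(OCc4ccccc4)c(OC)cc3c2-c2ccc(OCc5ccccc5)cc2OC)ccc1OCc1ccccc1 | intermediate
26 | 3-(4-hydroxy-3-methoxybenzyl)-4-(4-hydroxy-2-methoxyphenyl)-6,8-dimethoxynaphthalene-2,7-diol | COc1cc(Cc2c(O)cc3c(OC)c(O)c(OC)cc3c2-c2ccc(O)cc2OC)ccc1O | target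

**Step count**

Total step count: 17.
Longest linear sequence: 14 steps from syringaldehyde (steps 1–5 and 9–17).

**The three steps most likely to fail**

1. **Step 15 (ring closure).**
   - What may go wrong: after loading on the ring A vinyl group the ruthenium may be held by the neighbouring 8-methoxy oxygen and turn over slowly. The crowded 1,1-disubstituted enol ether may never be engaged. At the temperature then needed, the enol ether may lose its silyl group.
   - Fallback: the same C1=C2 bond is made by carbonyl–olefin metathesis with a stoichiometric titanium alkylidene at the ester oxidation level, with neither ruthenium nor a silyl enol ether.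
   - Course: it sets out from aldehyde 18. Pinnick oxidation (NaClO2, NaH2PO4, 2-methylbut-2-ene, t-BuOH/H2O) should give the acrylic acid F1. O-alkylation of its carboxylate (BnBr, K2CO3, DMF), which is indifferent to crowding at the carbonyl carbon, gives the benzyl ester F2. The Takai–Utimoto ethylidene reagent (TiCl4, Zn, cat. PbCl2, TMEDA, CH3CHBr2, THF/CH2Cl2, 65 °C) exchanges onto the vinyl group and olefinates the ester carbonyl intramolecularly to the 2-benzyloxynaphthalene F3. Hydrogenolysis of all four benzyl ethers under the conditions of step 17 rejoins the route at 26.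

2. **Step 9 (carbocupration and alkylation).**
   - What may go wrong: alkylation of the ester-stabilised alkenylcopper may be slow. During that time it may leak through the copper allenolate, eroding the alkene geometry, or it may simply be protonated on work-up.
   - Fallback: the C3–CH2 bond is made by palladium-catalysed cross-coupling instead of copper alkylation.
   - Course: it sets out from ynoate 7, with 9 and 12 as before. Alkenylcopper 15 is generated as in step 9 but quenched at −78 °C with I2, a trap fast enough to outrun isomerisation, to give the α-iodoacrylate F4. Bromide 12 is converted with Zn dust and LiCl in THF into the benzylzinc bromide F5. Negishi coupling (Pd(OAc)2, SPhos, THF, 25–50 °C) replaces iodine by the benzyl group with retention and rejoins the route at 16. Palladium sits trans to ring A in this coupling, so the vinyl group is out of reach for a Heck cyclisation.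

3. **Step 14 (enol silylation).**
   - What may go wrong: deprotonation may compete at the doubly activated C3 methylene. The silyl group may be lost by hydrolysis during isolation. The donor–acceptor alkene may rotate if more forcing, Lewis-acidic silylation has to be used.
   - Fallback: the silyl enol ether is made by carbonyl methylenation, with no enolate at all.
   - Course: it sets out from aldehyde 18 by way of the acrylic acid F1 (Pinnick oxidation as above). TBSCl and imidazole in DMF give the silyl ester F6. Petasis methylenation of the silyl ester carbonyl (Cp2TiMe2, toluene, 70 °C) should deliver the silyl enol ether directly, rejoining the route at 22.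

**Further compounds**

F1 | step 15 | (2E)-2-[4-(benzyloxy)-3-methoxybenzyl]-3-[4-(benzyloxy)-2-ethenyl-3,5-dimethoxyphenyl]-3-[4-(benzyloxy)-2-methoxyphenyl]prop-2-enoic acid | C=Cc1c(OC)c(OCc2ccccc2)c(OC)cc1/C(c1ccc(OCc2ccccc2)cc1OC)=C(/Cc1ccc(OCc2ccccc2)c(OC)c1)C(=O)O
F2 | step 15 | benzyl (2E)-2-[4-(benzyloxy)-3-methoxybenzyl]-3-[4-(benzyloxy)-2-ethenyl-3,5-dimethoxyphenyl]-3-[4-(benzyloxy)-2-methoxyphenyl]prop-2-enoate | C=Cc1c(OC)c(OCc2ccccc2)c(OC)cc1/C(c1ccc(OCc2ccccc2)cc1OC)=C(/Cc1ccc(OCc2ccccc2)c(OC)c1)C(=O)OCc1ccccc1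
F3 | step 15 | 2,7-bis(benzyloxy)-3-[4-(benzyloxy)-3-methoxybenzyl]-4-[4-(benzyloxy)-2-methoxyphenyl]-6,8-dimethoxynaphthalene | COc1cc(Cc2c(OCc6ccccc6)cc3c(OC)c(OCc4ccccc4)c(OC)cc3c2-c2ccc(OCc5ccccc5)cc2OC)ccc1OCc1ccccc1
F4 | step 9 | methyl (2Z)-3-[4-(benzyloxy)-2-ethenyl-3,5-dimethoxyphenyl]-3-[4-(benzyloxy)-2-methoxyphenyl]-2-iodoprop-2-enoate | C=Cc1c(OC)c(OCc2ccccc2)c(OC)cc1/C(c1ccc(OCc2ccccc2)cc1OC)=C(/I)C(=O)OC
F5 | step 9 | [4-(benzyloxy)-3-methoxybenzyl]zinc bromide | COc1cc(C[Zn]Br)ccc1OCc1ccccc1
F6 | step 14 | tert-butyldimethylsilyl (2E)-2-[4-(benzyloxy)-3-methoxybenzyl]-3-[4-(benzyloxy)-2-ethenyl-3,5-dimethoxyphenyl]-3-[4-(benzyloxy)-2-methoxyphenyl]prop-2-enoate | C=Cc1c(OC)c(OCc2ccccc2)c(OC)cc1/C(c1ccc(OCc2ccccc2)cc1OC)=C(/Cc1ccc(OCc2ccccc2)c(OC)c1)C(=O)O[Si](C)(C)C(C)(C)C
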